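**Plan**
1. Retrosynthesis: the C6=C7 alkene is taken back to an allylic C7 acetate on an 8(17)-ene and C3 is re-oxygenated. The decalin is then cut at C9–C10 and C4–C5 to an acyclic epoxy polyene. The chain is cut at C9–C11 (sp2–sp3 coupling) and C8–C17 (carbometalation of an enyne made from geranylacetone).
2. Enabling feature: rings A and B form a trans-fused decalin in which C4, C10 and C8 are the 1,5-spaced branch carbons of a head-to-tail isoprenoid chain. C8 carries an exocyclic methylene (C17) next to C9, and the equatorial C18 oxygen on C4 is the E-terminal carbon of that chain.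
3. Forward: geranylacetone → enyne → E-allylic alcohol → silylmethyl vinyl iodide → coupling with the C11–C15 enoate → Sharpless epoxide. One Lewis-acid event then closes ring A (C4–C5) and ring B (C9–C10) and releases C8=C17 from an allylsilane.
4. Stereochemistry: the (2R,3R)-epoxide is the only source of chirality. Its anti opening sets C4, the E C5=C10 alkene sets the trans fusion (C5, C10), and the allylsilane geometry sets C9. The C3 hydroxyl is then removed and C6=C7 is introduced last.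

Key step: step 8

Remark: ring atoms carry labdane numbers (ring A = C1–C5, C10; ring B = C5–C10; C9 bears the C11–C16 side chain; C17 = exocyclic CH2; C18 = oxygenated carbon on C4; C19 and C20 = methyls on C4 and C10).
Assumption: geranylacetone is used as the pure 5E isomer.

**Step 1**
Reactants: 1 (5E)-6,10-dimethylundeca-5,9-dien-2-one (geranylacetone)
Product: 3 (5E)-6,10-dimethylundeca-5,9-dien-1-yne, via enol phosphate 2 (not isolated)
Conditions: LiN(iPr)2 (1.1 equiv), THF, −78 °C; ClP(O)(OEt)2, −78 °C → rt; then LiN(iPr)2 (2.3 equiv), −78 °C → rt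
Reagents that add atoms: none
Why: kinetic enolisation of the methyl ketone on the methyl side, O-phosphorylation and base-induced elimination (enol phosphate route from methyl ketones to terminal alkynes) should give the enyne without touching the 5E alkene.

**Step 2**
Reactants: 3 (5E)-6,10-dimethylundeca-5,9-dien-1-yne
Product: 4 (2E,6E)-2,6-dimethylundeca-2,6-dien-10-yn-1-ol
Conditions: SeO2 (0.3 equiv), t-BuOOH (3 equiv), salicylic acid (0.1 equiv), CH2Cl2, rt
Reagents that add atoms: tert-butyl hydroperoxide CC(C)(C)OO (terminal oxidant); selenium dioxide O=[Se]=O (oxygen carrier)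
Why: SeO2 allylic hydroxylation (ene reaction, then [2,3]-sigmatropic shift) should attack the E-methyl group of the terminal, most exposed trisubstituted alkene and leave the alkyne alone, giving the 2E allylic alcohol.

**Step 3**
Reactants: 4 (2E,6E)-2,6-dimethylundeca-2,6-dien-10-yn-1-ol; 5 (trimethylsilyl)methylmagnesium chloride
Product: 7 (2E,6E,10Z)-11-iodo-2,6-dimethyl-10-[(trimethylsilyl)methyl]undeca-2,6,10-trien-1-ol, via alkenylcopper alkoxide 6 (not isolated)
Conditions: 5 (3.2 equiv), CuBr·SMe2 (2.1 equiv), Et2O/Me2S, −45 → −10 °C; then I2 (2.2 equiv), THF, −45 → 0 °C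
Reagents that add atoms: iodine II
Why: after the first equivalent of 5 has deprotonated the hydroxyl, syn-carbocupration of the terminal alkyne places CH2SiMe3 on the internal carbon and copper on the terminal one, and iodinolysis with retention should give the 10Z vinyl iodide (iodine cis to CH2SiMe3).

**Step 4**
Reactants: 8 methyl but-2-ynoate; 9 vinylmagnesium bromide
Product: 10 methyl (2E)-3-methylpenta-2,4-dienoate
Conditions: 9 (1.1 equiv), CuBr·SMe2 (1.1 equiv), THF, −78 °C; then 8, −78 °C; MeOH, then aq. NH4Cl at −78 °C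
Reagents that add atoms: none
Why: syn conjugate addition of the vinylcopper reagent to the ynoate and protonation at −78 °C should leave vinyl and hydrogen cis, which is the 2E dienoate.

**Step 5**
Reactants: 7 (2E,6E,10Z)-11-iodo-2,6-dimethyl-10-[(trimethylsilyl)methyl]undeca-2,6,10-trien-1-ol; 10 methyl (2E)-3-methylpenta-2,4-dienoate
Product: 12 methyl (2E,6Z,10E,14E)-16-hydroxy-3,11,15-trimethyl-7-[(trimethylsilyl)methyl]hexadeca-2,6,10,14-tetraenoate, via alkylborane 11 (not isolated)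
Conditions: 10, 9-BBN-H, THF, 0 °C → rt; then 7, Pd(dppf)Cl2 (5 mol%), AsPh3, Cs2CO3, DMF/THF/H2O, rt
Reagents that add atoms: none
Why: 9-BBN should hydroborate only the terminal CH2=CH of the dienoate, and the B-alkyl Suzuki–Miyaura coupling joins that sp3 carbon to the vinyl iodide with retention of alkene geometry while ester, hydroxyl and allylsilane are tolerated.

**Step 6**
Reactants: 12 methyl (2E,6Z,10E,14E)-16-hydroxy-3,11,15-trimethyl-7-[(trimethylsilyl)methyl]hexadeca-2,6,10,14-tetraenoate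
Product: 13 methyl (2E,6Z,10E)-13-[(2R,3R)-3-(hydroxymethyl)-3-methyloxiran-2-yl]-3,11-dimethyl-7-[(trimethylsilyl)methyl]trideca-2,6,10-trienoate
Conditions: Ti(OiPr)4, D-(−)-diethyl tartrate, t-BuOOH (anhydrous, isooctane), 4 Å molecular sieves, CH2Cl2, −20 °C
Reagents that add atoms: tert-butyl hydroperoxide CC(C)(C)OO
Why: Sharpless asymmetric epoxidation acts only on the allylic alcohol alkene, and with D-(−)-diethyl tartrate the oxygen should be delivered to the face that gives the (2R,3R)-epoxide.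

**Step 7**
Reactants: 13 methyl (2E,6Z,10E)-13-[(2R,3R)-3-(hydroxymethyl)-3-methyloxiran-2-yl]-3,11-dimethyl-7-[(trimethylsilyl)methyl]trideca-2,6,10-trienoate
Product: 14 methyl (2E,6Z,10E)-13-[(2R,3R)-3-({[tert-butyl(dimethyl)silyl]oxy}methyl)-3-methyloxiran-2-yl]-3,11-dimethyl-7-[(trimethylsilyl)methyl]trideca-2,6,10-trienoate
Conditions: TBSCl, imidazole, DMF, 0 °C → rt
Reagents that add atoms: tert-butyl(chloro)dimethylsilane CC(C)(C)[Si](C)(C)Cl
Why: silylation of the primary alcohol gives an ether that cannot take part in the epoxide opening as an ester would.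

**Step 8**
Reactants: 14 methyl (2E,6Z,10E)-13-[(2R,3R)-3-({[tert-butyl(dimethyl)silyl]oxy}methyl)-3-methyloxiran-2-yl]-3,11-dimethyl-7-[(trimethylsilyl)methyl]trideca-2,6,10-trienoate
Product: 15 methyl (2E)-5-[(1R,4aS,5S,6R,8aS)-5-({[tert-butyl(dimethyl)silyl]oxy}methyl)-6-hydroxy-5,8a-dimethyl-2-methylidenedecahydronaphthalen-1-yl]-3-methylpent-2-enoate
Conditions: MeAlCl2 (2.5 equiv), CH2Cl2, −78 °C; aq. NaHCO3 work-up
Reagents that add atoms: none
Why: MeAlCl2 binds the epoxide oxygen, the C5=C10 alkene opens the C4–O bond from the rear (C4–C5 forms), the tertiary C10 cation is captured by C9 of the allylsilane (C9–C10 forms), and the β-silyl cation at C8 loses the silyl group so that only the C8=C17 exocyclic alkene results. The closest known reaction type is the Lewis-acid-promoted, epoxide-initiated polyene cyclization terminated by an allylsilane. Ring A closes 6-endo at the trisubstituted alkene and ring B closes 6-endo at the allylsilane, both through chair transition states. C3 keeps the epoxide configuration and ends equatorial, C4 is inverted so that the E-placed CH2OTBS becomes equatorial and the methyl axial, anti addition across the E C5=C10 alkene gives the trans ring fusion, and the allylsilane geometry (C7 trans to C11) places the C9 side chain equatorial. The step needs opening at the tertiary epoxide carbon and complete chair–chair bicyclization ahead of hydride shift to a C3 ketone or a stop after ring A. The tertiary C4, the strongly nucleophilic allylsilane placed for six-membered closure and the unreactive electron-poor enoate alkene should secure this.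

**Step 9**
Reactants: 15 methyl (2E)-5-[(1R,4aS,5S,6R,8aS)-5-({[tert-butyl(dimethyl)silyl]oxy}methyl)-6-hydroxy-5,8a-dimethyl-2-methylidenedecahydronaphthalen-1-yl]-3-methylpent-2-enoate
Product: 16 methyl (2E)-5-[(1R,4aS,5S,6R,8aS)-5-({[tert-butyl(dimethyl)silyl]oxy}methyl)-6-[(1H-imidazole-1-carbothioyl)oxy]-5,8a-dimethyl-2-methylidenedecahydronaphthalen-1-yl]-3-methylpent-2-enoate
Conditions: 1,1'-thiocarbonyldiimidazole (3 equiv), DMAP (0.2 equiv), toluene, 90 °C
Reagents that add atoms: 1,1'-thiocarbonyldiimidazole S=C(n1ccnc1)n1ccnc1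
Why: thioacylation of the hindered equatorial C3 hydroxyl prepares the C3–O bond for radical cleavage (first half of a Barton–McCombie deoxygenation).

**Step 10**
Reactants: 16 methyl (2E)-5-[(1R,4aS,5S,6R,8aS)-5-({[tert-butyl(dimethyl)silyl]oxy}methyl)-6-[(1H-imidazole-1-carbothioyl)oxy]-5,8a-dimethyl-2-methylidenedecahydronaphthalen-1-yl]-3-methylpent-2-enoate
Product: 17 methyl (2E)-5-[(1R,4aS,5S,8aS)-5-({[tert-butyl(dimethyl)silyl]oxy}methyl)-5,8a-dimethyl-2-methylidenedecahydronaphthalen-1-yl]-3-methylpent-2-enoate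
Conditions: Bu3SnH (2 equiv), AIBN (0.2 equiv), toluene, 110 °C
Reagents that add atoms: none
Why: Barton–McCombie deoxygenation, in which the stannyl radical adds to the thiocarbonyl group, the C3–O bond fragments and the secondary radical is reduced by Bu3SnH without touching a stereocenter.

**Step 11**
Reactants: 17 methyl (2E)-5-[(1R,4aS,5S,8aS)-5-({[tert-butyl(dimethyl)silyl]oxy}methyl)-5,8a-dimethyl-2-methylidenedecahydronaphthalen-1-yl]-3-methylpent-2-enoate
Product: 18 methyl (2E)-5-[(1R,4aS,5S,8aS)-5-(hydroxymethyl)-5,8a-dimethyl-2-methylidenedecahydronaphthalen-1-yl]-3-methylpent-2-enoate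
Conditions: Bu4NF, THF, 0 °C → rt
Reagents that add atoms: none
Why: fluoride-induced desilylation frees the C18 hydroxyl while the ester and the exocyclic alkene are inert.

**Step 12**
Reactants: 18 methyl (2E)-5-[(1R,4aS,5S,8aS)-5-(hydroxymethyl)-5,8a-dimethyl-2-methylidenedecahydronaphthalen-1-yl]-3-methylpent-2-enoate
Product: 19 methyl (2E)-5-[(1S,3S,4aS,5S,8aR)-3-hydroxy-5-(hydroxymethyl)-5,8a-dimethyl-2-methylidenedecahydronaphthalen-1-yl]-3-methylpent-2-enoate (same skeleton and configuration as 18, new axial hydroxyl at C7)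
Conditions: SeO2 (0.5 equiv), t-BuOOH (2 equiv), CH2Cl2, 0 °C → rt
Reagents that add atoms: tert-butyl hydroperoxide CC(C)(C)OO (terminal oxidant); selenium dioxide O=[Se]=O (oxygen carrier)
Why: SeO2 allylic hydroxylation of the exocyclic C8=C17 alkene should occur at the ring CH2 (C7) and not at the hindered tertiary C9–H, giving mainly the axial alcohol, whose configuration is erased in step 14, while the electron-poor enoate is not attacked.

**Step 13**
Reactants: 19 methyl (2E)-5-[(1S,3S,4aS,5S,8aR)-3-hydroxy-5-(hydroxymethyl)-5,8a-dimethyl-2-methylidenedecahydronaphthalen-1-yl]-3-methylpent-2-enoate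
Product: 20 methyl (2E)-5-[(1S,3S,4aS,5S,8aR)-3-acetoxy-5-(acetoxymethyl)-5,8a-dimethyl-2-methylidenedecahydronaphthalen-1-yl]-3-methylpent-2-enoate
Conditions: Ac2O, pyridine, DMAP (cat.), CH2Cl2, rt
Reagents that add atoms: acetic anhydride CC(=O)OC(C)=O
Why: acetylation of both hydroxyls installs the C18 acetate of the target and turns the C7 hydroxyl into an allylic leaving group.

**Step 14**
Reactants: 20 methyl (2E)-5-[(1S,3S,4aS,5S,8aR)-3-acetoxy-5-(acetoxymethyl)-5,8a-dimethyl-2-methylidenedecahydronaphthalen-1-yl]-3-methylpent-2-enoate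
Product: 21 methyl (2E)-5-[(1R,4aS,5S,8aS)-5-(acetoxymethyl)-5,8a-dimethyl-2-methylidene-1,2,4a,5,6,7,8,8a-octahydronaphthalen-1-yl]-3-methylpent-2-enoate
Conditions: Pd(PPh3)4 (5 mol%), Et3N, 1,4-dioxane, 100 °C
Reagents that add atoms: none
Why: zerovalent palladium should ionise only the allylic C7 acetate to the C7–C8–C17 π-allyl complex, whose only β-hydrogens are on C6, so β-hydride elimination can give only the C6=C7/C8=C17 diene (palladium-catalysed elimination of an allylic acetate to a 1,3-diene).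

**Compound list**
1 | (5E)-6,10-dimethylundeca-5,9-dien-2-one (geranylacetone) | CC(=O)CC/C=C(\C)CCC=C(C)C | starting material
2 | diethyl (5E)-6,10-dimethylundeca-1,5,9-trien-2-yl phosphate | C=C(OP(=O)(OCC)OCC)CC/C=C(\C)CCC=C(C)C | intermediate (not isolated)
3 | (5E)-6,10-dimethylundeca-5,9-dien-1-yne | C#CCC/C=C(\C)CCC=C(C)C | intermediate
4 | (2E,6E)-2,6-dimethylundeca-2,6-dien-10-yn-1-ol | C#CCC/C=C(\C)CC/C=C(\C)CO | intermediate
5 | (trimethylsilyl)methylmagnesium chloride | C[Si](C)(C)C[Mg]Cl | starting material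
6 | chloromagnesium alkoxide of (2E,6E,10Z)-11-cuprio-2,6-dimethyl-10-[(trimethylsilyl)methyl]undeca-2,6,10-trien-1-ol | [Cu]/C=C(\C[Si](C)(C)C)CC/C=C(\C)CC/C=C(\C)CO[Mg]Cl | intermediate (not isolated)
7 | (2E,6E,10Z)-11-iodo-2,6-dimethyl-10-[(trimethylsilyl)methyl]undeca-2,6,10-trien-1-ol | I/C=C(\C[Si](C)(C)C)CC/C=C(\C)CC/C=C(\C)CO | intermediate
8 | methyl but-2-ynoate | CC#CC(=O)OC | starting material
9 | vinylmagnesium bromide | C=C[Mg]Br | starting material
10 | methyl (2E)-3-methylpenta-2,4-dienoate | C=C/C(C)=C/C(=O)OC | intermediate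
11 | methyl (2E)-5-(9-borabicyclo[3.3.1]nonan-9-yl)-3-methylpent-2-enoate | COC(=O)/C=C(\C)CCB1C2CCCC1CCC2 | intermediate (not isolated)
12 | methyl (2E,6Z,10E,14E)-16-hydroxy-3,11,15-trimethyl-7-[(trimethylsilyl)methyl]hexadeca-2,6,10,14-tetraenoate | COC(=O)/C=C(\C)CC/C=C(\C[Si](C)(C)C)CC/C=C(\C)CC/C=C(\C)CO | intermediate
13 | methyl (2E,6Z,10E)-13-[(2R,3R)-3-(hydroxymethyl)-3-methyloxiran-2-yl]-3,11-dimethyl-7-[(trimethylsilyl)methyl]trideca-2,6,10-trienoate | COC(=O)/C=C(\C)CC/C=C(\C[Si](C)(C)C)CC/C=C(\C)CC[C@H]1O[C@]1(C)CO | intermediate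
14 | methyl (2E,6Z,10E)-13-[(2R,3R)-3-({[tert-butyl(dimethyl)silyl]oxy}methyl)-3-methyloxiran-2-yl]-3,11-dimethyl-7-[(trimethylsilyl)methyl]trideca-2,6,10-trienoate | COC(=O)/C=C(\C)CC/C=C(\C[Si](C)(C)C)CC/C=C(\C)CC[C@H]1O[C@]1(C)CO[Si](C)(C)C(C)(C)C | intermediate
15 | methyl (2E)-5-[(1R,4aS,5S,6R,8aS)-5-({[tert-butyl(dimethyl)silyl]oxy}methyl)-6-hydroxy-5,8a-dimethyl-2-methylidenedecahydronaphthalen-1-yl]-3-methylpent-2-enoate | C=C1CC[C@@H]2[C@@](C)(CO[Si](C)(C)C(C)(C)C)[C@H](O)CC[C@@]2(C)[C@@H]1CC/C(C)=C/C(=O)OC | intermediate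
16 | methyl (2E)-5-[(1R,4aS,5S,6R,8aS)-5-({[tert-butyl(dimethyl)silyl]oxy}methyl)-6-[(1H-imidazole-1-carbothioyl)oxy]-5,8a-dimethyl-2-methylidenedecahydronaphthalen-1-yl]-3-methylpent-2-enoate | C=C1CC[C@@H]2[C@@](C)(CO[Si](C)(C)C(C)(C)C)[C@H](OC(=S)n3ccnc3)CC[C@@]2(C)[C@@H]1CC/C(C)=C/C(=O)OC | intermediate
17 | methyl (2E)-5-[(1R,4aS,5S,8aS)-5-({[tert-butyl(dimethyl)silyl]oxy}methyl)-5,8a-dimethyl-2-methylidenedecahydronaphthalen-1-yl]-3-methylpent-2-enoate | C=C1CC[C@@H]2[C@@](C)(CO[Si](C)(C)C(C)(C)C)CCC[C@@]2(C)[C@@H]1CC/C(C)=C/C(=O)OC | intermediate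
18 | methyl (2E)-5-[(1R,4aS,5S,8aS)-5-(hydroxymethyl)-5,8a-dimethyl-2-methylidenedecahydronaphthalen-1-yl]-3-methylpent-2-enoate | C=C1CC[C@@H]2[C@@](C)(CO)CCC[C@@]2(C)[C@@H]1CC/C(C)=C/C(=O)OC | intermediate
19 | methyl (2E)-5-[(1S,3S,4aS,5S,8aR)-3-hydroxy-5-(hydroxymethyl)-5,8a-dimethyl-2-methylidenedecahydronaphthalen-1-yl]-3-methylpent-2-enoate | C=C1[C@@H](O)C[C@@H]2[C@@](C)(CO)CCC[C@@]2(C)[C@@H]1CC/C(C)=C/C(=O)OC | intermediate
20 | methyl (2E)-5-[(1S,3S,4aS,5S,8aR)-3-acetoxy-5-(acetoxymethyl)-5,8a-dimethyl-2-methylidenedecahydronaphthalen-1-yl]-3-methylpent-2-enoate | C=C1[C@@H](OC(C)=O)C[C@@H]2[C@@](C)(COC(C)=O)CCC[C@@]2(C)[C@@H]1CC/C(C)=C/C(=O)OC | intermediate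
21 | methyl (2E)-5-[(1R,4aS,5S,8aS)-5-(acetoxymethyl)-5,8a-dimethyl-2-methylidene-1,2,4a,5,6,7,8,8a-octahydronaphthalen-1-yl]-3-methylpent-2-enoate | C=C1C=C[C@@H]2[C@@](C)(COC(C)=O)CCC[C@@]2(C)[C@@H]1CC/C(C)=C/C(=O)OC | target

**Step count**
Total: 14 steps. Longest linear sequence: 13 steps (steps 1–3 and 5–14, from 1 to 21); step 4 is a one-step branch.

**Steps most likely to fail, with fallbacks**

Step 8. The activated epoxide may rearrange by hydride shift to a C3 ketone, or the cascade may stop after ring A through proton loss from the C10 cation or protodesilylation before C9–C10 closes. The fallback sets out from 13 and comes back at 18. The unprotected epoxy alcohol 13 would be treated with Et2AlCl so that the aluminium alkoxide delivers the Lewis acid to the epoxide oxygen from within. This should give methyl (2E)-5-[(1R,4aS,5S,6R,8aS)-6-hydroxy-5-(hydroxymethyl)-5,8a-dimethyl-2-methylidenedecahydronaphthalen-1-yl]-3-methylpent-2-enoate F1. With 1,1'-thiocarbonyldiimidazole this 1,3-diol would be closed to the cyclic 3,18-thionocarbonate of F1 (a fused 1,3-dioxane-2-thione) F2. Bu3SnH/AIBN should cleave this ring at the secondary C3–O bond to give the 18-O-[(tributylstannylsulfanyl)carbonyl] derivative of 18 F3. K2CO3 in methanol would then release 18.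

Step 3. Carbometalation of the unactivated alkyne in the presence of the magnesium alkoxide may be slow or regiochemically impure, and the alkenylcopper may be lost before iodination. The fallback sets out from 4 and comes back at 12, building the allylsilane by hydroalumination–iodination and cross-coupling and the C11–C12 bond by sulfone alkylation.
- Compound 4 would be silylated (TBSCl, imidazole) to tert-butyl{[(2E,6E)-2,6-dimethylundeca-2,6-dien-10-yn-1-yl]oxy}dimethylsilane F4.
- n-BuLi and paraformaldehyde would give (6E,10E)-12-{[tert-butyl(dimethyl)silyl]oxy}-7,11-dimethyldodeca-6,10-dien-2-yn-1-ol F5.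
- Alkoxide-directed trans-hydroalumination with NaAlH2(OCH2CH2OMe)2 followed by I2 should give (2Z,6E,10E)-12-{[tert-butyl(dimethyl)silyl]oxy}-3-iodo-7,11-dimethyldodeca-2,6,10-trien-1-ol F6.
- Coupling with Me3SiCH2MgCl and Pd(PPh3)4 with retention would give (2Z,6E,10E)-12-{[tert-butyl(dimethyl)silyl]oxy}-7,11-dimethyl-3-[(trimethylsilyl)methyl]dodeca-2,6,10-trien-1-ol F7.
- CBr4/PPh3 would give the allylic bromide [(2E,6E,10Z)-12-bromo-2,6-dimethyl-10-[(trimethylsilyl)methyl]dodeca-2,6,10-trien-1-yl]oxy(tert-butyl)dimethylsilane F8.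
- Alkylation of the sodium salt of methyl (2E)-3-methyl-4-(phenylsulfonyl)but-2-enoate (itself from methyl (2E)-4-bromo-3-methylbut-2-enoate and PhSO2Na) at the sulfonyl-bearing carbon would give methyl (2E,6Z,10E,14E)-16-{[tert-butyl(dimethyl)silyl]oxy}-3,11,15-trimethyl-4-(phenylsulfonyl)-7-[(trimethylsilyl)methyl]hexadeca-2,6,10,14-tetraenoate F9, as a mixture of C4 epimers.
- Reductive desulfonylation (Na(Hg), Na2HPO4, MeOH, −20 °C) would give methyl (2E,6Z,10E,14E)-16-{[tert-butyl(dimethyl)silyl]oxy}-3,11,15-trimethyl-7-[(trimethylsilyl)methyl]hexadeca-2,6,10,14-tetraenoate F10.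
- Bu4NF would then give 12.

Step 12. Over-oxidation to the enone, attack at C9, or sluggish reaction at the hindered exocyclic alkene could erode the late-stage hydroxylation. The fallback sets out from 18 and comes back at 21, replacing hydroxylation by ene-type chlorination. Compound 18 would be acetylated to methyl (2E)-5-[(1R,4aS,5S,8aS)-5-(acetoxymethyl)-5,8a-dimethyl-2-methylidenedecahydronaphthalen-1-yl]-3-methylpent-2-enoate F11. Chlorination with N-chlorosuccinimide and catalytic PhSeCl should put chlorine on C17 and move the alkene to C7=C8, giving methyl 18-acetoxy-17-chloro-ent-labda-7,13E-dien-15-oate (labdane numbering; ring stereocenters as in 18) F12. Pd(PPh3)4/Et3N in hot dioxane would ionise this allylic chloride to the same C7–C8–C17 π-allyl complex as in step 14, and β-hydride elimination from C6 would give 21.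

**Further compounds**
F1 | step 8 | methyl (2E)-5-[(1R,4aS,5S,6R,8aS)-6-hydroxy-5-(hydroxymethyl)-5,8a-dimethyl-2-methylidenedecahydronaphthalen-1-yl]-3-methylpent-2-enoate | C=C1CC[C@@H]2[C@@](C)(CO)[C@H](O)CC[C@@]2(C)[C@@H]1CC/C(C)=C/C(=O)OC
F2 | step 8 | cyclic 3,18-thionocarbonate of F1 (fused 1,3-dioxane-2-thione) | C=C1CC[C@@H]2[C@@]3(C)COC(=S)O[C@@H]3CC[C@@]2(C)[C@@H]1CC/C(C)=C/C(=O)OC
F3 | step 8 | 18-O-[(tributylstannylsulfanyl)carbonyl] derivative of 18 | C=C1CC[C@@H]2[C@@](C)(COC(=O)S[Sn](CCCC)(CCCC)CCCC)CCC[C@@]2(C)[C@@H]1CC/C(C)=C/C(=O)OC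
F4 | step 3 | tert-butyl{[(2E,6E)-2,6-dimethylundeca-2,6-dien-10-yn-1-yl]oxy}dimethylsilane | C#CCC/C=C(\C)CC/C=C(\C)CO[Si](C)(C)C(C)(C)C
F5 | step 3 | (6E,10E)-12-{[tert-butyl(dimethyl)silyl]oxy}-7,11-dimethyldodeca-6,10-dien-2-yn-1-ol | OCC#CCC/C=C(\C)CC/C=C(\C)CO[Si](C)(C)C(C)(C)C
F6 | step 3 | (2Z,6E,10E)-12-{[tert-butyl(dimethyl)silyl]oxy}-3-iodo-7,11-dimethyldodeca-2,6,10-trien-1-ol | OC/C=C(\I)CC/C=C(\C)CC/C=C(\C)CO[Si](C)(C)C(C)(C)C
F7 | step 3 | (2Z,6E,10E)-12-{[tert-butyl(dimethyl)silyl]oxy}-7,11-dimethyl-3-[(trimethylsilyl)methyl]dodeca-2,6,10-trien-1-ol | OC/C=C(\C[Si](C)(C)C)CC/C=C(\C)CC/C=C(\C)CO[Si](C)(C)C(C)(C)C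
F8 | step 3 | [(2E,6E,10Z)-12-bromo-2,6-dimethyl-10-[(trimethylsilyl)methyl]dodeca-2,6,10-trien-1-yl]oxy(tert-butyl)dimethylsilane | BrC/C=C(\C[Si](C)(C)C)CC/C=C(\C)CC/C=C(\C)CO[Si](C)(C)C(C)(C)C
F9 | step 3 | methyl (2E,6Z,10E,14E)-16-{[tert-butyl(dimethyl)silyl]oxy}-3,11,15-trimethyl-4-(phenylsulfonyl)-7-[(trimethylsilyl)methyl]hexadeca-2,6,10,14-tetraenoate (C4 epimers) | COC(=O)/C=C(\C)C(C/C=C(\C[Si](C)(C)C)CC/C=C(\C)CC/C=C(\C)CO[Si](C)(C)C(C)(C)C)S(=O)(=O)c1ccccc1
F10 | step 3 | methyl (2E,6Z,10E,14E)-16-{[tert-butyl(dimethyl)silyl]oxy}-3,11,15-trimethyl-7-[(trimethylsilyl)methyl]hexadeca-2,6,10,14-tetraenoate | COC(=O)/C=C(\C)CC/C=C(\C[Si](C)(C)C)CC/C=C(\C)CC/C=C(\C)CO[Si](C)(C)C(C)(C)C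
F11 | step 12 | methyl (2E)-5-[(1R,4aS,5S,8aS)-5-(acetoxymethyl)-5,8a-dimethyl-2-methylidenedecahydronaphthalen-1-yl]-3-methylpent-2-enoate | C=C1CC[C@@H]2[C@@](C)(COC(C)=O)CCC[C@@]2(C)[C@@H]1CC/C(C)=C/C(=O)OC
F12 | step 12 | methyl 18-acetoxy-17-chloro-ent-labda-7,13E-dien-15-oate | ClCC1=CC[C@@H]2[C@@](C)(COC(C)=O)CCC[C@@]2(C)[C@@H]1CC/C(C)=C/C(=O)OC
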